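(Readings and results stem from a simulated flask from invented constants, noise included.)

- In a one-step first-order world, a product's gap to its plateau shrinks by a fixed factor per half-life, whatever the charge. These are the flasks, readings and questions:

| flask | Q | remark | time |
|---|---|---|---|
| dawn | 0.050 M | run made earlier |  |
| spring | 0.20 M | run made earlier |  |
| flask | 0.10 M |  | 15 d |

- dawn (time / d: Q / %, L / %, D / %): 1.25: 2.1, 40.1, 2.0; 4.00: 0, 63.7, 2.7; 6.00: 0, 67.0, 0.9; 10.0: 1.1, 66.3, 1.3; 15.0: 0, 66.3, 0.7; 20.0: 0, 66.3, 0.1
- spring (time / d: Q / %, L / %, D / %): 3.00: 1.7, 61.5, 0.7; 6.00: 0.5, 67.1, 0.1; 10.0: 0.4, 66.5, 0; 12.0: 0.8, 67.0, 0; 15.0: 0.4, 67.1, 0; 20.0: 0.4, 67.0, 0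

(scatter of a reading: 1 percentage point)

- percent here means Q units held: one J or L or Z counts as two
- percent here means Q units held: one X counts as three
- the numbers in the tables scatter by 1 percentage point (one standard deviation)
- on the list of suspects stand: Q <-> D; D -> E; 2 Q -> J; Q + J -> X; J -> L; Q + D -> Z
- the reaction counts as stopped when no species that holds the Q changes by six tenths of a point or more over the second half of the time

- why nothing more happens at 15 d, or that something still does (it is still moving / forward and back rates have come level / all of Q has reacted)
- share of the Q used up at 15 d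
- L at 15 d, in percent of the Q charged

- Read that half-life from the dawn run: L's gap at 1.25 d gives 0.933 d.
- Now fold time and half-life into one number, the half-lives of L's gap that fit into the flask's time, 16.1.
- The last readings of the two runs average a plateau of 66.7%. At 7.50 d, where the second half of the time starts, that number leaves a gap of 0.25 percentage points below it, against the 0.6 points the stopping rule allows. So you expect L to have stopped.
- Is one number enough? For the timing, it seems so: the spring run, at 4.00 times the dawn charge, reads 0.832 d.
- For the amount, it is not. The plateau is a second reading, 66.3% at dawn and 67.0% in spring, and Q reads zero within the scatter.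
- The forecast says all of Q has reacted, 99.7% used and L 66.7%: “the reaction has stopped because Q is consumed”.
- The flask gives all of Q has reacted, with >99.9% of Q used and L at 66.6%.

    Q ⇌ D (K = 0.720, k = 0.0410 min⁻¹)
    D → E (k = 3.20 × 10⁻⁴ min⁻¹)
    2 Q → J (k = 0.270 M⁻¹ min⁻¹)
    Q + J → X (k = 0.0280 M⁻¹ min⁻¹)
    J → L (k = 5.40 × 10⁻⁴ min⁻¹)
    Q + D → Z (k = 0.0920 M⁻¹ min⁻¹)

- In this flask, J into L has a half-life of 0.89 d by that step alone, short against 15 d. Your 16.1 half-lives span 15 d; at 7.50 d they left a gap of 0.25 points, and the flask then holds J at 0.205%.
- Read at 3.36 d instead, this flask's L has moved by 5 points from its value at 15 d.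
- The neighbour flask at 0.040 M of Q lies below the dawn charge. If the half-life holds there, 16.1 half-lives again put L at its plateau, near 66.7%. Computed, that flask gives L 66.5%, with Q 0.045% left.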